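Plagilin is a C2-symmetric dimer whose halves are held only by the biaryl bond C1–C1' between the catechol rings A and A'. Each terminus sits ortho to the arylethyl chain (C2) and para to the C4 oxygen. The route rests on cutting this bond into two copies of one monomer. The key step, a nickel-catalysed reductive homocoupling, doubles the complete fifteen-carbon half in one operation. The site is encoded by a bromine that the para-directing C4 oxygen places on ring A. The precursor is an (E)-2-bromostilbene with a dibenzyl-protected catechol. One final hydrogenation then saturates both alkenes and frees all four phenols.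

Key step: step 3

Assumption: only C2 and C2' carry substituents ortho to the axis, so rotation about C1–C1' is fast at room temperature and the target has no stereogenic element to control.

Step 1
Reactants: 1 3,4-bis(benzyloxy)benzaldehyde
Product: 2 4,5-bis(benzyloxy)-2-bromobenzaldehyde
Conditions: Br2 (1.1 equiv), NaOAc (1.5 equiv), AcOH, rt, dark
Reagents that add atoms: bromine, BrBr
Why: Electrophilic aromatic bromination goes to C6 of the aldehyde, the position para to the C3 benzyloxy group (the C4 oxygen is tied up in conjugation with the para formyl group and C2 is flanked on both sides), while NaOAc traps HBr so that the benzyl ethers survive.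

Step 2
Reactants: 2 4,5-bis(benzyloxy)-2-bromobenzaldehyde; 3 diethyl (3-methoxybenzyl)phosphonate
Product: 4 (E)-1,2-bis(benzyloxy)-4-bromo-5-[2-(3-methoxyphenyl)ethenyl]benzene
Conditions: KOtBu (1.2 equiv), THF, 0 °C to rt
Reagents that add atoms: none
Why: Horner–Wadsworth–Emmons olefination with the semi-stabilised benzylic phosphonate anion gives the E-alkene through reversible, sterically controlled addition and syn-elimination of the oxaphosphetane, and the aryl bromide and the ethers are inert to KOtBu at this temperature.

Step 3
Reactants: 4 (E)-1,2-bis(benzyloxy)-4-bromo-5-[2-(3-methoxyphenyl)ethenyl]benzene (two molecules)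
Product: 5 4,4',5,5'-tetrakis(benzyloxy)-2,2'-bis[(E)-2-(3-methoxyphenyl)ethenyl]-1,1'-biphenyl
Conditions: NiCl2(PPh3)2 (10 mol %), PPh3 (20 mol %), Zn dust (1.5 equiv), Et4NI (1 equiv), dry THF (concentrated), 50 °C, Ar, dark
Reagents that add atoms: none
Why: Zn reduces the divalent nickel of NiCl2(PPh3)2 to zerovalent nickel, which inserts into the C–Br bond of 4; Zn then reduces the aryl nickel bromide to a monovalent aryl nickel species that adds a second molecule of 4, and the trivalent diaryl nickel bromide reductively eliminates the C1–C1' bond, iodide from Et4NI speeding the electron transfer from Zn. The closest known reaction type is the nickel-catalysed, zinc-driven reductive homocoupling of aryl halides (catalytic Ullmann-type biaryl synthesis), which tolerates one ortho substituent per ring as well as ether groups. No ring is closed, and no stereocentre or stable axis is created, because only C2 and C2' carry ortho substituents. The step needs site selectivity, and the C–Br bond encodes it completely, so the closure of ring A onto ring B to a 9,10-dihydrophenanthrene, which an oxidative C–H coupling of the bibenzyl would favour, cannot occur. It also needs chemoselectivity against hydrodebromination and C–O insertion, which dry THF, high concentration and PPh3 (a ligand that does not activate aryl or benzyl ethers at 50 °C) should secure. Since both partners are the same molecule there is no cross-selectivity problem, and any E/Z drift of the alkenes is harmless because step 4 erases them.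

Step 4
Reactants: 5 4,4',5,5'-tetrakis(benzyloxy)-2,2'-bis[(E)-2-(3-methoxyphenyl)ethenyl]-1,1'-biphenyl
Product: 6 plagilin, 2,2'-bis[2-(3-methoxyphenyl)ethyl]-1,1'-biphenyl-4,4',5,5'-tetraol
Conditions: H2 (1–4 bar), 10% Pd/C, THF/MeOH, rt; filtration and concentration under Ar
Reagents that add atoms: none
Why: Heterogeneous catalytic hydrogenation adds H2 to both stilbene alkenes and hydrogenolyses the four benzylic C–O bonds in the same operation, whereas the aryl methyl ethers and the biaryl bond are inert to Pd/C and no stereocentre arises.

Compound list
1 | 3,4-bis(benzyloxy)benzaldehyde | O=Cc1ccc(OCc2ccccc2)c(OCc2ccccc2)c1 | starting material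
2 | 4,5-bis(benzyloxy)-2-bromobenzaldehyde | O=Cc1cc(OCc2ccccc2)c(OCc2ccccc2)cc1Br | intermediate
3 | diethyl (3-methoxybenzyl)phosphonate | CCOP(=O)(Cc1cccc(OC)c1)OCC | starting material
4 | (E)-1,2-bis(benzyloxy)-4-bromo-5-[2-(3-methoxyphenyl)ethenyl]benzene | COc1cccc(/C=C/c2cc(OCc3ccccc3)c(OCc3ccccc3)cc2Br)c1 | intermediate
5 | 4,4',5,5'-tetrakis(benzyloxy)-2,2'-bis[(E)-2-(3-methoxyphenyl)ethenyl]-1,1'-biphenyl | COc1cccc(/C=C/c2cc(OCc3ccccc3)c(OCc3ccccc3)cc2-c2cc(OCc3ccccc3)c(OCc3ccccc3)cc2/C=C/c2cccc(OC)c2)c1 | intermediate
6 | plagilin, 2,2'-bis[2-(3-methoxyphenyl)ethyl]-1,1'-biphenyl-4,4',5,5'-tetraol | COc1cccc(CCc2cc(O)c(O)cc2-c2cc(O)c(O)cc2CCc2cccc(OC)c2)c1 | target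

Total step count: 4
Longest linear sequence: 4

Steps most likely to fail

Step 3. Oxidative addition at the electron-rich, ortho-substituted C–Br bond may be slow. Protonolysis of the aryl nickel species (hydrodebromination) and binding of the nickel by the stilbene alkenes could then outrun the coupling. The fallback replaces the reductive homocoupling by a polarity-differentiated cross-coupling and sets out from 4. Half of the material is converted by Miyaura borylation (B2pin2, PdCl2(dppf), KOAc, dioxane, 80 °C) into the pinacol boronate (E)-2-{4,5-bis(benzyloxy)-2-[2-(3-methoxyphenyl)ethenyl]phenyl}-4,4,5,5-tetramethyl-1,3,2-dioxaborolane F1. This is joined to the other half of 4 by Suzuki–Miyaura coupling (Pd(OAc)2, SPhos, K3PO4, toluene/H2O, 90 °C), and the sequence comes back to the route at 5.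

Step 4. The stepwise hydrogenolysis may stall when the polar, partly debenzylated phenols foul the catalyst. The electron-rich bis-catechol may also be oxidised by air on the palladium surface during filtration. The fallback separates the two tasks, avoids a metal surface in the last operation, and sets out from 5. Diimide reduction (TsNHNH2, NaOAc, THF/H2O, reflux) saturates only the alkenes and gives 4,4',5,5'-tetrakis(benzyloxy)-2,2'-bis[2-(3-methoxyphenyl)ethyl]-1,1'-biphenyl F2. Lewis-acid debenzylation with a cation scavenger (BCl3, pentamethylbenzene, CH2Cl2, −78 °C, under Ar) spares the aryl methyl ethers and comes back to the route at 6.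

Step 2. Addition of the phosphonate anion to the electron-rich aldehyde, hindered by the ortho bromine, may be sluggish, leaving time for base-induced degradation of the aldehyde. The fallback builds the alkene from the other side and sets out from 2. Wittig methylenation (MePPh3Br, KOtBu, THF, 0 °C) gives the styrene 1,2-bis(benzyloxy)-4-bromo-5-ethenylbenzene F3. A Heck reaction with 3-iodoanisole (Pd(OAc)2, Bu4NCl, NaHCO3, DMF, 70 °C) consumes the aryl iodide well before the hindered, electron-rich aryl bromide can react, and it comes back to the route at 4.

Further compounds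
F1 | step 3 | (E)-2-{4,5-bis(benzyloxy)-2-[2-(3-methoxyphenyl)ethenyl]phenyl}-4,4,5,5-tetramethyl-1,3,2-dioxaborolane | COc1cccc(/C=C/c2cc(OCc3ccccc3)c(OCc3ccccc3)cc2B2OC(C)(C)C(C)(C)O2)c1
F2 | step 4 | 4,4',5,5'-tetrakis(benzyloxy)-2,2'-bis[2-(3-methoxyphenyl)ethyl]-1,1'-biphenyl | COc1cccc(CCc2cc(OCc3ccccc3)c(OCc3ccccc3)cc2-c2cc(OCc3ccccc3)c(OCc3ccccc3)cc2CCc2cccc(OC)c2)c1
F3 | step 2 | 1,2-bis(benzyloxy)-4-bromo-5-ethenylbenzene | C=Cc1cc(OCc2ccccc2)c(OCc2ccccc2)cc1Br
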